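**Plan**
1. The retrosynthesis first cuts the interflavanyl bond C4(upper)–C6(lower), giving a C4 cation of the upper unit and ring A of the lower unit. Both halves are then the same 2,3-cis-3,4-trans flavan-3,4-diol (isomelacacidin skeleton), so one monomer, 11, serves twice.
2. In 11 the O1–C2 bond of the pyran ring C is cut. C2 is benzylic to the catechol ring B and lies six atoms from the ring A phenol oxygen, so it is the far carbon of a cis-epoxide that the phenoxide can open. The epoxy alcohol goes back to a Z allylic alcohol, a propargylic alcohol, and finally aldehyde 3 plus alkyne 5.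
3. Forward: 3 + 5 → carbinol 7 → Z alkene 8 → epoxy alcohol 9 → ring C closed (11) → diacetate 12 (nucleophile) and 4-thioether 14 (electrophile) → AgBF4-promoted coupling joins the two chromane units (16) → deacetylation and hydrogenolysis.
4. Stereochemistry: C4 comes from a BINOL/Ti(OiPr)4 alkynylation, C3 from hydroxyl-directed epoxidation of the Z alkene, and C2 from inversion in the ring closure (2,3-cis). The upper C4 is set when the lower ring A attacks the cation anti to the 3-acetoxy group (3,4-trans).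

Key step: step 7

Assumption: the alkynylation in step 4 is taken to attack the same aldehyde face as in the benzaldehyde/phenylacetylene case, which makes (R)-BINOL the ligand for the (1R) carbinol 7; if a trial run shows the opposite sense, (S)-BINOL is used.

**Step 1**
Reactants: 1 2,3,4-trihydroxybenzaldehyde
Product: 2 3,4-bis(benzyloxy)-2-hydroxybenzaldehyde
Conditions: BnBr (2.1 equiv), K2CO3 (2.1 equiv), DMF, rt
Reagents that add atoms: benzyl bromide, BrCc1ccccc1
Why: Williamson etherification under stoichiometric control; the 2-hydroxyl is held in a hydrogen bond to the formyl oxygen and is the poorest nucleophile, so O-4 and O-3 should be benzylated and O-2 left free.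

**Step 2**
Reactants: 2 3,4-bis(benzyloxy)-2-hydroxybenzaldehyde
Product: 3 3,4-bis(benzyloxy)-2-[(tert-butyldimethylsilyl)oxy]benzaldehyde
Conditions: TBSCl, imidazole, DMF, rt
Reagents that add atoms: tert-butyldimethylsilyl chloride, CC(C)(C)[Si](C)(C)Cl
Why: Standard phenol silylation; the silyl ether masks the ring A oxygen that becomes O1 and can later be removed by fluoride without acid.

**Step 3**
Reactants: 4 3,4-bis(benzyloxy)benzaldehyde
Product: 5 1,2-bis(benzyloxy)-4-ethynylbenzene
Conditions: dimethyl (1-diazo-2-oxopropyl)phosphonate, K2CO3, MeOH, 0 °C to rt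
Reagents that add atoms: dimethyl (1-diazo-2-oxopropyl)phosphonate, COP(=O)(OC)C(=[N+]=[N-])C(C)=O
Why: Ohira–Bestmann form of the Seyferth–Gilbert homologation, which converts an aryl aldehyde into the terminal alkyne under mild base that benzyl ethers tolerate.

**Step 4**
Reactants: 3 3,4-bis(benzyloxy)-2-[(tert-butyldimethylsilyl)oxy]benzaldehyde; 5 1,2-bis(benzyloxy)-4-ethynylbenzene
Product: 7 (1R)-1-{3,4-bis(benzyloxy)-2-[(tert-butyldimethylsilyl)oxy]phenyl}-3-[3,4-bis(benzyloxy)phenyl]prop-2-yn-1-ol, via alkynylzinc 6 (not isolated)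
Conditions: 5 (2 equiv), ZnEt2 (2 equiv), toluene, reflux; then (R)-BINOL (20 mol%), Ti(OiPr)4 (50 mol%), CH2Cl2, rt; then 3, rt; aq NH4Cl
Reagents that add atoms: none
Why: Catalytic enantioselective alkynylzinc addition to an aryl aldehyde (BINOL/Ti(OiPr)4 system); the chiral catalyst formed from Ti(OiPr)4 and BINOL holds the aldehyde so that the alkynyl group attacks one face and sets the (R) carbinol centre (later C4), the only centre in the route that comes from a chiral reagent.

**Step 5**
Reactants: 7 (1R)-propargylic alcohol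
Product: 8 (1R,2Z)-1-{3,4-bis(benzyloxy)-2-[(tert-butyldimethylsilyl)oxy]phenyl}-3-[3,4-bis(benzyloxy)phenyl]prop-2-en-1-ol
Conditions: H2 (1 atm), Pd/CaCO3 poisoned with Pb(OAc)2 (Lindlar catalyst), quinoline, EtOAc, rt
Reagents that add atoms: none
Why: Lindlar semihydrogenation adds hydrogen syn to the alkyne and should stop at the Z alkene, leaving benzyl ethers, the silyl ether and the carbinol centre untouched.

**Step 6**
Reactants: 8 (1R,2Z)-allylic alcohol
Product: 9 (S)-{3,4-bis(benzyloxy)-2-[(tert-butyldimethylsilyl)oxy]phenyl}{(2R,3S)-3-[3,4-bis(benzyloxy)phenyl]oxiran-2-yl}methanol (threo cis-epoxy alcohol)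
Conditions: mCPBA, NaHCO3, CH2Cl2, 0 °C
Reagents that add atoms: meta-chloroperoxybenzoic acid, OOC(=O)c1cccc(Cl)c1
Why: Hydroxyl-directed peracid epoxidation of a Z allylic alcohol; allylic 1,3-strain puts the carbinol hydrogen in the alkene plane and the hydrogen-bonded peracid delivers oxygen on the hydroxyl side, which should give the threo cis-epoxide and so set the future C3 (and the epoxide carbon C2), while the bicarbonate buffer protects the electron-rich aryl epoxide from acid.

**Step 7**
Reactants: 9 threo cis-epoxy alcohol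
Product: 11 (2R,3R,4S)-7,8-bis(benzyloxy)-2-[3,4-bis(benzyloxy)phenyl]-3,4-dihydro-2H-chromene-3,4-diol (7,8,3′,4′-tetra-O-benzylisomelacacidin), via phenoxide 10 (not isolated)
Conditions: TBAF (1.2 equiv), THF, 0 °C to rt; then AcOH
Reagents that add atoms: none
Why: Fluoride cleaves the aryl silyl ether, and the freed ring A phenoxide (O1) attacks the benzylic epoxide carbon C2 in an intramolecular SN2 opening, the epoxide oxygen becoming the C3 hydroxyl. The closest known reaction types are the opening of 3-aryl-2,3-epoxy alcohols by phenoxides at the benzylic carbon and the phenol/epoxide cyclization used to make flavan-3-ols. The pyran ring C closes in the 6-endo-tet mode. C2 is set by inversion at the cis-epoxide carbon, which places the ring B aryl cis to the C3 hydroxyl, while C3 and C4 are carried over unchanged from 9 (3,4-trans from the threo relationship). The step needs attack at C2 rather than 5-exo attack at C3 or Payne migration of the epoxide; this should be secured by the benzylic activation of C2 by the para-oxygenated ring B, by the inductive deactivation of C3 by the neighbouring C4 hydroxyl, and by the phenoxide being present in far higher concentration than the alkoxide.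

**Step 8**
Reactants: 11 tetra-O-benzylisomelacacidin
Product: 12 (2R,3S,4S)-7,8-bis(benzyloxy)-2-[3,4-bis(benzyloxy)phenyl]-3,4-dihydro-2H-chromene-3,4-diyl diacetate (2,3-cis-3,4-trans)
Conditions: Ac2O, pyridine, DMAP (cat.), rt
Reagents that add atoms: acetic anhydride, CC(=O)OC(C)=O
Why: Routine acetylation that turns both hydroxyls into non-nucleophilic esters; the 3-acetate later steers substitution at C4 and the 4-acetate is a leaving group only towards hard Lewis acids.

**Step 9**
Reactants: 12 diacetate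
Product: 14 (2R,3S,4S)-4-(benzylsulfanyl)-7,8-bis(benzyloxy)-2-[3,4-bis(benzyloxy)phenyl]-3,4-dihydro-2H-chromen-3-yl acetate (3,4-trans), via cation acetoxytrifluoroborate 13 (not isolated)
Conditions: BnSH (3 equiv), BF3·OEt2 (20 mol%), CH2Cl2, −40 °C
Reagents that add atoms: phenylmethanethiol, SCc1ccccc1
Why: Lewis acid thiolysis of a flavan C4 ester (SN1); BF3 takes up the C4 acetate as acetoxytrifluoroborate, the benzylic cation of this ion pair is stabilized by the para 7-benzyloxy group and by O1, and the thiol should add anti to the axial 3-acetoxy group, which installs a soft leaving group and returns BF3 together with acetic acid.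

**Step 10**
Reactants: 14 4-thioether; 12 diacetate
Product: 16 3-O-acetyl-7,8,3′,4′-tetra-O-benzylepimesquitol-(4β→6)-3,4-di-O-acetyl-7,8,3′,4′-tetra-O-benzylisomelacacidin (both units 2,3-cis-3,4-trans), via cation tetrafluoroborate 15 (not isolated)
Conditions: 12 (3 equiv), AgBF4 (1.5 equiv), 2,6-di-tert-butyl-4-methylpyridine (2 equiv), 4 Å molecular sieves, THF, −20 to 0 °C, dark, slow addition of 14
Reagents that add atoms: none
Why: Thiophilic activation of the thioether by AgBF4 removes the sulfur as silver benzylthiolate and leaves the flavan-4-ylium ion paired with the non-nucleophilic tetrafluoroborate, which undergoes Friedel–Crafts capture by C6 of ring A of 12 (ortho to the 7-ether oxygen, para to O1), a biomimetic interflavanyl coupling; the acetates of 12 are inert to the soft promoter, the hindered pyridine takes up the HBF4 released, and the 3-acetoxy group should send the arene to the opposite face, setting the upper C4 (3,4-trans).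

**Step 11**
Reactants: 16 octabenzyl ether triacetate
Product: 17 7,8,3′,4′-tetra-O-benzylepimesquitol-(4β→6)-7,8,3′,4′-tetra-O-benzylisomelacacidin (octabenzyl ether of the target)
Conditions: K2CO3 (cat.), MeOH/THF, rt
Reagents that add atoms: none
Why: Zemplén-type transesterification removes the three acetates by acyl–oxygen cleavage, so no stereocentre is touched and the phenols stay protected while base is present.

**Step 12**
Reactants: 17 octabenzyl ether
Product: 18 epimesquitol-(4β→6)-isomelacacidin, (2R,3R,4S)-2-(3,4-dihydroxyphenyl)-6-[(2R,3R,4S)-2-(3,4-dihydroxyphenyl)-3,7,8-trihydroxy-3,4-dihydro-2H-chromen-4-yl]-3,4-dihydro-2H-chromene-3,4,7,8-tetrol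
Conditions: H2 (1 atm), Pd(OH)2/C, THF/MeOH/H2O, rt; filtration under argon, lyophilisation
Reagents that add atoms: none
Why: Hydrogenolysis of the eight aryl benzyl ethers under neutral conditions and short contact time, which should leave the secondary benzylic C4 hydroxyl and the interflavanyl bond intact.

**Compound list**
1 | 2,3,4-trihydroxybenzaldehyde | O=Cc1ccc(O)c(O)c1O | starting material
2 | 3,4-bis(benzyloxy)-2-hydroxybenzaldehyde | O=Cc1ccc(OCc2ccccc2)c(OCc2ccccc2)c1O | intermediate
3 | 3,4-bis(benzyloxy)-2-[(tert-butyldimethylsilyl)oxy]benzaldehyde | O=Cc1ccc(OCc2ccccc2)c(OCc2ccccc2)c1O[Si](C)(C)C(C)(C)C | intermediate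
4 | 3,4-bis(benzyloxy)benzaldehyde | O=Cc1ccc(OCc2ccccc2)c(OCc2ccccc2)c1 | starting material
5 | 1,2-bis(benzyloxy)-4-ethynylbenzene | C#Cc1ccc(OCc2ccccc2)c(OCc2ccccc2)c1 | intermediate
6 | ethyl{[3,4-bis(benzyloxy)phenyl]ethynyl}zinc | CC[Zn]C#Cc1ccc(OCc2ccccc2)c(OCc2ccccc2)c1 | intermediate
7 | (1R)-1-{3,4-bis(benzyloxy)-2-[(tert-butyldimethylsilyl)oxy]phenyl}-3-[3,4-bis(benzyloxy)phenyl]prop-2-yn-1-ol | O[C@H](C#Cc1ccc(OCc2ccccc2)c(OCc2ccccc2)c1)c1ccc(OCc2ccccc2)c(OCc2ccccc2)c1O[Si](C)(C)C(C)(C)C | intermediate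
8 | (1R,2Z)-1-{3,4-bis(benzyloxy)-2-[(tert-butyldimethylsilyl)oxy]phenyl}-3-[3,4-bis(benzyloxy)phenyl]prop-2-en-1-ol | O[C@H](/C=C\c1ccc(OCc2ccccc2)c(OCc2ccccc2)c1)c1ccc(OCc2ccccc2)c(OCc2ccccc2)c1O[Si](C)(C)C(C)(C)C | intermediate
9 | (S)-{3,4-bis(benzyloxy)-2-[(tert-butyldimethylsilyl)oxy]phenyl}{(2R,3S)-3-[3,4-bis(benzyloxy)phenyl]oxiran-2-yl}methanol | O[C@H]([C@H]1O[C@H]1c1ccc(OCc2ccccc2)c(OCc2ccccc2)c1)c1ccc(OCc2ccccc2)c(OCc2ccccc2)c1O[Si](C)(C)C(C)(C)C | intermediate
10 | tetrabutylammonium phenoxide of desilylated 9 | O[C@H]([C@H]1O[C@H]1c1ccc(OCc2ccccc2)c(OCc2ccccc2)c1)c1ccc(OCc2ccccc2)c(OCc2ccccc2)c1[O-].CCCC[N+](CCCC)(CCCC)CCCC | intermediate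
11 | (2R,3R,4S)-7,8-bis(benzyloxy)-2-[3,4-bis(benzyloxy)phenyl]-3,4-dihydro-2H-chromene-3,4-diol | c1cc2c(c(OCc3ccccc3)c1OCc1ccccc1)O[C@H](c1ccc(OCc3ccccc3)c(OCc3ccccc3)c1)[C@H](O)[C@H]2O | intermediate
12 | (2R,3S,4S)-7,8-bis(benzyloxy)-2-[3,4-bis(benzyloxy)phenyl]-3,4-dihydro-2H-chromene-3,4-diyl diacetate | c1cc2c(c(OCc3ccccc3)c1OCc1ccccc1)O[C@H](c1ccc(OCc3ccccc3)c(OCc3ccccc3)c1)[C@H](OC(C)=O)[C@H]2OC(C)=O | intermediate
13 | (2R,3R)-3-acetoxy-7,8-bis(benzyloxy)-2-[3,4-bis(benzyloxy)phenyl]-3,4-dihydro-2H-chromen-4-ylium acetoxytrifluoroborate (open benzylic C4 cation, ion pair formed with BF3) | c1cc2c(c(OCc3ccccc3)c1OCc1ccccc1)O[C@H](c1ccc(OCc3ccccc3)c(OCc3ccccc3)c1)[C@H](OC(C)=O)[CH+]2.CC(=O)O[B-](F)(F)F | intermediate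
14 | (2R,3S,4S)-4-(benzylsulfanyl)-7,8-bis(benzyloxy)-2-[3,4-bis(benzyloxy)phenyl]-3,4-dihydro-2H-chromen-3-yl acetate | c1cc2c(c(OCc3ccccc3)c1OCc1ccccc1)O[C@H](c1ccc(OCc3ccccc3)c(OCc3ccccc3)c1)[C@H](OC(C)=O)[C@H]2SCc1ccccc1 | intermediate
15 | (2R,3R)-3-acetoxy-7,8-bis(benzyloxy)-2-[3,4-bis(benzyloxy)phenyl]-3,4-dihydro-2H-chromen-4-ylium tetrafluoroborate (open benzylic C4 cation, ion pair formed with AgBF4) | c1cc2c(c(OCc3ccccc3)c1OCc1ccccc1)O[C@H](c1ccc(OCc3ccccc3)c(OCc3ccccc3)c1)[C@H](OC(C)=O)[CH+]2.F[B-](F)(F)F | intermediate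
16 | octabenzyl ether triacetate of the target (upper 3-OAc; lower 3-OAc and 4-OAc) | c1ccccc1COc1ccc([C@H]2Oc3c(ccc(OCc5ccccc5)c3OCc3ccccc3)[C@H](c3cc4c(c(OCc5ccccc5)c3OCc3ccccc3)O[C@H](c3ccc(OCc5ccccc5)c(OCc5ccccc5)c3)[C@H](OC(C)=O)[C@H]4OC(C)=O)[C@H]2OC(C)=O)cc1OCc1ccccc1 | intermediate
17 | octabenzyl ether of the target | c1ccccc1COc1ccc([C@H]2Oc3c(ccc(OCc5ccccc5)c3OCc3ccccc3)[C@H](c3cc4c(c(OCc5ccccc5)c3OCc3ccccc3)O[C@H](c3ccc(OCc5ccccc5)c(OCc5ccccc5)c3)[C@H](O)[C@H]4O)[C@H]2O)cc1OCc1ccccc1 | intermediate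
18 | epimesquitol-(4β→6)-isomelacacidin (CNP0143773.2) | Oc1ccc([C@H]2Oc3c(ccc(O)c3O)[C@H](c3cc4c(c(O)c3O)O[C@H](c3ccc(O)c(O)c3)[C@H](O)[C@H]4O)[C@H]2O)cc1O | target

**Count and risks**
Total steps: 12. Longest linear sequence: 11 steps (steps 1, 2 and 4 to 12; step 3 is the side branch).

Step 10. The benzylated, tri-oxygenated ring A of 12 may capture the cation too slowly, so that the cation is spent in self-condensation of 14 or in attack at C5 or ring B. The fallback makes the bond at the free-phenol level, as the plant presumably does. It sets out from 11: hydrogenolysis (H2, Pd(OH)2/C, THF/MeOH) should give isomelacacidin F1. Kept in 0.1 M aqueous HCl at rt, F1 ionizes reversibly at C4, and C6 of a second molecule, now ortho to a free 7-hydroxyl, should capture the cation anti to the axial 3-hydroxyl. The reaction is stopped at low conversion, the dimer separated on Sephadex LH-20 and the monomer recycled. This comes back to the route at 18.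

Step 7. The phenoxide may open the epoxide at C3 in the 5-exo mode, the C4 alkoxide may shift the epoxide (Payne rearrangement), or the electron-rich epoxide may ionize and lose the cis relationship. The fallback avoids the epoxide altogether. It sets out from 8: hydrogen-bond-directed syn dihydroxylation (OsO4, TMEDA, CH2Cl2, −78 °C; then aq Na2SO3) should add both hydroxyls on the alkene face beside the carbinol hydroxyl and give the (1S,2S,3S) triol F2. TBAF then gives the phenol F3. Mitsunobu closure (PPh3, DIAD, THF, 0 °C) should displace the activated benzylic hydroxyl at the future C2 by the phenol with inversion; the six-membered closure is the only SN2 path of the phenoxide that ends at a benzylic carbon. This comes back to the route at 11.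

Step 4. Facial selection may be eroded by the bulky ortho silyloxy group, or the silyl group may migrate to the new zinc alkoxide. The fallback sets the centre by reduction instead of addition. It sets out from 3 and 5: the lithium acetylide of 5 (n-BuLi, THF, −78 °C) adds to 3 to give the racemic carbinol F4. MnO2 (CH2Cl2, rt) gives the ynone F5. Corey–Bakshi–Shibata reduction ((S)-2-methyl-CBS-oxazaborolidine, BH3·SMe2, THF, −30 °C), with the ortho-disubstituted aryl as the large group and the alkynyl as the small group, should give the (1R) carbinol. This comes back to the route at 7.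

**Further compounds**
F1 | step 10 | isomelacacidin, (2R,3R,4S)-2-(3,4-dihydroxyphenyl)-3,4-dihydro-2H-chromene-3,4,7,8-tetrol | c1cc2c(c(O)c1O)O[C@H](c1ccc(O)c(O)c1)[C@H](O)[C@H]2O
F2 | step 7 | (1S,2S,3S)-1-{3,4-bis(benzyloxy)-2-[(tert-butyldimethylsilyl)oxy]phenyl}-3-[3,4-bis(benzyloxy)phenyl]propane-1,2,3-triol | O[C@H]([C@@H](O)[C@@H](O)c1ccc(OCc2ccccc2)c(OCc2ccccc2)c1)c1ccc(OCc2ccccc2)c(OCc2ccccc2)c1O[Si](C)(C)C(C)(C)C
F3 | step 7 | (1S,2S,3S)-1-[3,4-bis(benzyloxy)-2-hydroxyphenyl]-3-[3,4-bis(benzyloxy)phenyl]propane-1,2,3-triol | O[C@H]([C@@H](O)[C@@H](O)c1ccc(OCc2ccccc2)c(OCc2ccccc2)c1)c1ccc(OCc2ccccc2)c(OCc2ccccc2)c1O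
F4 | step 4 | racemic 1-{3,4-bis(benzyloxy)-2-[(tert-butyldimethylsilyl)oxy]phenyl}-3-[3,4-bis(benzyloxy)phenyl]prop-2-yn-1-ol | OC(C#Cc1ccc(OCc2ccccc2)c(OCc2ccccc2)c1)c1ccc(OCc2ccccc2)c(OCc2ccccc2)c1O[Si](C)(C)C(C)(C)C
F5 | step 4 | 1-{3,4-bis(benzyloxy)-2-[(tert-butyldimethylsilyl)oxy]phenyl}-3-[3,4-bis(benzyloxy)phenyl]prop-2-yn-1-one | O=C(C#Cc1ccc(OCc2ccccc2)c(OCc2ccccc2)c1)c1ccc(OCc2ccccc2)c(OCc2ccccc2)c1O[Si](C)(C)C(C)(C)C
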